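If a rate falls by the same factor in each equal span of time, the last gain tells what is still to come, so I read the runs for that factor. This is what I had, and what was asked.

| flask | starting material | partner | second reagent | third reagent | protic impurity | remark | time |
|---|---|---|---|---|---|---|---|
| Wednesday's | 0.020 M | 0.10 M | 0.018 M | 0.022 M | 0.020 M | run made earlier |  |
| Monday's | 0.020 M | 0.10 M | 0.0090 M | 0.022 M | 0.020 M | run made earlier |  |
| Sunday's | 0.020 M | 0.10 M | 0.036 M | 0.022 M | 0.020 M | run made earlier |  |
| Saturday's | 0.010 M | 0.10 M | 0.018 M | 0.022 M | 0.020 M | run made earlier |  |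
| alpha | 0.020 M | 0.100 M | 0.0180 M | 0.0220 M | 0.0200 M | everything together at the start | 3.0 d |
| eta | 0.020 M | 0.100 M (fed, over 40 h) | 0.0180 M | 0.0220 M | 0.0200 M | all else is in the flask from the start; the feed brings no volume worth counting | 3.0 d |
| zeta | 0.020 M (fed, over 40 h) | 0.100 M | 0.0180 M | 0.0220 M | 0.0200 M | all else is in the flask from the start; the feed brings no volume worth counting | 3.0 d |

Wednesday's run (percent of the starting material charged)

| time / h | over-reaction product / % | target / % |
|---|---|---|
| 4.00 | 7.0 | 12.6 |
| 10.0 | 28.6 | 13.1 |
| 20.0 | 49.3 | 5.1 |
| 30.0 | 57.8 | 2.2 |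
| 40.0 | 62.1 | 0.4 |

Monday's run (percent of the starting material charged)

| time / d | over-reaction product / % | target / % |
|---|---|---|
| 0.250 | 9.1 | 9.1 |
| 0.500 | 20.6 | 6.5 |
| 1.04 | 32.7 | 2.4 |
| 2.08 | 39.1 | 0.1 |
| 4.00 | 41.8 | 0.4 |

Sunday's run (percent of the starting material charged)

| time / d | over-reaction product / % | target / % |
|---|---|---|
| 0.625 | 48.7 | 7.8 |
| 1.25 | 64.1 | 2.1 |
| 2.00 | 69.4 | 0.7 |
| 3.00 | 70.7 | 0 |
| 4.00 | 71.0 | 0 |

Saturday's run (percent of the starting material charged)

| time / d | over-reaction product / % | target / % |
|---|---|---|
| 0.250 | 18.5 | 17.1 |
| 0.500 | 46.1 | 12.0 |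
| 1.04 | 71.9 | 3.7 |
| 2.08 | 84.7 | 0.6 |
| 4.00 | 90.3 | 0.3 |

(scatter of a reading: 0.3 percentage points)



- the flask that comes out highest in amount of over-reaction product, in percent of the starting material charged, or "all alike" when all lie within 1.5 percentage points (alpha / eta / zeta / all alike)
- over-reaction product at the end, in percent of the starting material charged, alpha
- over-reaction product at the end, in percent of the starting material charged, eta
- over-reaction product at the end, in percent of the starting material charged, zeta

I followed Wednesday's run, whose charges alpha repeats, through the sum of over-reaction product and target. In the first 4.00 h that sum grew by 0.0490 h⁻¹ of the charge. From 10.0 h to 20.0 h it gained 13 percentage points, and with 10.0 h to a span that rate was lower by a factor of 3.86. The next two spans gained 5.6 points and 2.5 points, so the rate fell by 2.27 and then by 2.24, the steady fall of a pseudo-first-order tail. As a reading, the share of one span's gain that the next span repeats was 0.444, and I called it the tail ratio. The gains after 40.0 h then sum to 2 points, and because 3.0 d leaves 3.20 further spans, nearly all of that arrives. From the 62.5% already reached, I committed alpha to 64.3%. None of the runs was fed, so I reckoned nothing for eta or zeta.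

The forecast named alpha as highest, with 64% there, 34% in zeta and 20% in eta, where it warned that “partner was never varied, so this is an assumption”.

The flask gave 65.6% in alpha, more than 58.6% in eta and 48.5% in zeta.

    starting material + partner → intermediate A (k = 29.0 L mol⁻¹ h⁻¹)
    second reagent + intermediate A → intermediate B (k = 72.0 L mol⁻¹ h⁻¹)
    third reagent + intermediate B → target (k = 5.80 L mol⁻¹ h⁻¹)
    partner + target → over-reaction product (k = 3.50 L mol⁻¹ h⁻¹)
    third reagent + protic impurity → quenched reagent (k = 2.10 L mol⁻¹ h⁻¹)

Alpha ended 1.3 points above my reckoning. In alpha, half of the turnover of the step from intermediate A to intermediate B was done by 1.08 h, earlier than the 0.299 d of the step from intermediate B to target, and at 3.00 d alpha still held 24.2% of the starting material charged as intermediate B, with 1.00% of the third reagent's own charge left.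

In the neighbour of alpha with 0.025 M of partner, the tail ratio of 0.444 gives the same 64.3%, for the sum and not for over-reaction product. The computed flask holds 63.6% in that sum, of which 22.0% is over-reaction product and 41.6% target.

The data were computed with constants of no real substance; noise was put on by code.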